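Readings and results were computed for substances that don't exist.

3 questions are asked about two flasks, Wednesday's and Saturday's: how much target each holds at the end, and which holds more.

| flask | starting material | protic impurity | catalyst | temperature | remark | time |
|---|---|---|---|---|---|---|
| ash | 0.050 M (fed, over 4.0 min) | 0.061 M | 0.5 mol% | 35 °C | run made earlier; the fed solution adds 1.0 times the starting volume |  |
| alder | 0.050 M (fed, over 4.0 min) | 0.24 M | 0.5 mol% | 46 °C | run made earlier; the fed solution adds 1.0 times the starting volume |  |
| maple | 0.065 M (fed, over 4.0 min) | 0.050 M | 0.5 mol% | 35 °C | run made earlier; the fed solution adds 1.0 times the starting volume |  |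
| Wednesday's | 0.050 M (fed, over 4.0 min) | 0.0500 M | 0.5 mol% | 40 °C | the fed solution adds 1.0 times the starting volume | 4.0 min |
| Saturday's | 0.15 M | 0.200 M | 0.5 mol% | 40 °C | everything together at the start, the whole solution of starting material included, so that from the start the volume is larger by 1.0 times the starting volume | 4.0 min |

| run | time / min | target / % |
|---|---|---|
| ash | 0.250 | 2 |
| ash | 0.833 | 11 |
| ash | 1.33 | 17 |
| ash | 2.00 | 29 |
| ash | 3.00 | 46 |
| ash | 4.00 | 54 |
| alder | 0.250 | 2 |
| alder | 0.833 | 12 |
| alder | 1.33 | 15 |
| alder | 2.00 | 28 |
| alder | 3.00 | 38 |
| alder | 4.00 | 52 |
| maple | 0.333 | 3 |
| maple | 1.00 | 20 |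
| maple | 2.00 | 33 |
| maple | 3.00 | 49 |
| maple | 4.00 | 62 |

(each reading ± 2 percentage points)

- which of the two ends with the higher amount of target, in percent of the starting material charged ("neither" if they lie within 2 percentage points) (Wednesday's / Saturday's / neither)
- target at the end, in percent of the starting material charged, Wednesday's
- target at the end, in percent of the starting material charged, Saturday's

- charges are per starting volume, the dose included; the dosed solution carries all of it
- what was read earlier has a scatter of 2 percentage points, one standard deviation
- where the amount of starting material changes, what is given in equivalents or mol% on it follows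
- percentages count the whole charge, also what has not yet gone in

We build the flask up one process at a time, and we watch its odds (a selectivity): the fraction of the charge that became target over the fraction that did not.

With the catalysed step alone, target at the end of a complete feed would stand at 100 percent. But ash ends at 54 %. Its target at 2.00 min, half of the feed time, is 29 %, about half of that end value, so target follows the feed, and we take Wednesday's and Saturday's as nearly complete at the end.

So we add one more process: a loss that, like the catalysed step, we suppose first order in starting material. Starting material then cancels from the ratio of the two rates, and the odds should go with catalyst concentration. Ash's odds are 1.17 and maple's are 1.63, a reading of 1.39 against 1.30 in catalyst at the same temperature, with impurity at 0.050 M in maple and 0.061 M in ash.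

Then come temperature and impurity. Alder, at 46 °C with 0.24 M of impurity, ends one scatter below ash, with odds of 1.08. We cannot part the two effects, so for 40 °C we take the mean, 1.13.

The feed dilutes the catalyst: the volume averages 1.50 starting volumes, so the catalyst concentration at that mean volume in such a run is 1.67 × 10⁻⁴ M. This gives the quantity we carry, the odds per unit of catalyst concentration, 6770 M⁻¹.

For Wednesday's, the odds of 1.13 give 53.1 % target. Saturday's holds 3.75 × 10⁻⁴ M of catalyst from the start, so its odds are 2.54 and its target 71.8 %. Our reckoning puts Saturday's higher.

The forecast differs. It gives 68 % for Wednesday's and 55 % for Saturday's, and so names Wednesday's. Its stated ground: “Build-up is therefore limited by the catalyst, and the reaction is close to zero order in starting material.”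

The flask gives 54.5 % for Wednesday's and 72.0 % for Saturday's, so Saturday's holds more.

    starting material + catalyst → catalyst + target (k = 481 M⁻¹ s⁻¹, Ea = 50.0 kJ mol⁻¹)
    starting material + target → side product B (k = 0.187 M⁻¹ s⁻¹, Ea = 39.0 kJ mol⁻¹)
    starting material → side product A (k = 0.0572 s⁻¹, Ea = 86.0 kJ mol⁻¹)
    starting material + protic impurity → quenched substrate (k = 0.00901 M⁻¹ s⁻¹, Ea = 65.0 kJ mol⁻¹)
    (constants at 40 °C)

In Wednesday's, the catalysed step used starting material at 1.4 times the rate of the step to side product A at 1.91 min, and at 1.1 times that rate at 4.00 min, a smaller ratio. The end odds are 1.20 in Wednesday's and 2.57 in Saturday's, a factor of 2.14 against 2.25 in catalyst concentration as we reckoned it. Applied to Wednesday's recipe with 0.3 mol% of catalyst, our 6770 M⁻¹ gives odds of 0.677, hence 40.4 % target, and that flask holds 42.1 %.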